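The synthesis rests on disconnecting the bond shared by the 1,2-dioxane and the γ-lactone, between C6 (quaternary, lactone oxygen) and C1 (peroxyhemiketal) of the 2,3,7-trioxabicyclo[4.3.0]nonan-8-one core. The 1,3-placement of hemiketal C1 and lactone carbonyl C8 around C6 is read as a latent cyclobutane-1,3-dione. The precursor is an acyclic α-methyl diazo ketone carrying the silylated tertiary peroxide. In one operation Wolff rearrangement gives a methyl alkyl ketene and [2+2] cycloaddition with ethoxyacetylene closes a cyclobutenone by forming C6–C1. Hydrolysis then erases the configuration at C6 in a dione, the tethered hydroperoxide picks one carbonyl as hemiketal and Baeyer–Villiger ring expansion gives the lactone.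

Key step: step 9

Assumption: the enantiomers of the ferrocenyl diphosphine (step 3) and of the binaphthoxide catalyst (step 4) are taken as those that give the configurations drawn; diazoethane is used as an ethereal solution made from N-ethyl-N-nitrosourea.

Step 1
Reactants: 1 5-hexyn-1-ol; 2 benzyl bromide
Product: 4 (E)-5-methyl-7-phenylhept-5-en-1-ol, via alkenylalane 3 (not isolated)
Conditions: AlMe3 (3 equiv), Cp2ZrCl2 (0.25 equiv), CH2Cl2, 0 to 23 °C; then 2, Pd(PPh3)4 (3 mol %), THF, 23 °C; aq. HCl work-up
Reagents that add atoms: trimethylaluminium C[Al](C)C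
Why: Negishi carboalumination adds methyl and aluminium syn across the terminal alkyne and the palladium-catalysed coupling of the alkenylalane with benzyl bromide goes with retention, so the trisubstituted alkene is formed as the E isomer (methyl cis to benzyl) while the hydroxyl is carried as its aluminium alkoxide.

Step 2
Reactants: 4 (E)-5-methyl-7-phenylhept-5-en-1-ol; 5 1-(triphenylphosphoranylidene)propan-2-one
Product: 7 (3E,8E)-8-methyl-10-phenyldeca-3,8-dien-2-one, via aldehyde 6 (not isolated)
Conditions: Dess–Martin periodinane, CH2Cl2, 0 to 23 °C; then 5, 23 °C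
Reagents that add atoms: none
Why: Dess–Martin oxidation gives the aldehyde without touching the alkene and the Wittig reaction of the stabilised acyl ylide delivers the (E)-enone.

Step 3
Reactants: 7 (3E,8E)-8-methyl-10-phenyldeca-3,8-dien-2-one
Product: 8 (4R,8E)-4,8-dimethyl-10-phenyldec-8-en-2-one
Conditions: MeMgBr (1.2 equiv), CuBr·SMe2 (5 mol %), (R)-1-[(S)-2-(diphenylphosphino)ferrocenyl]ethyldicyclohexylphosphine or its enantiomer (6 mol %), t-BuOMe, −75 °C
Reagents that add atoms: methylmagnesium bromide C[Mg]Br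
Why: Copper-catalysed asymmetric conjugate addition of the Grignard reagent to the acyclic (E)-enone is ligand-controlled, the ferrocenyl diphosphine directing methyl to the enone face that gives the 4R centre.

Step 4
Reactants: 8 (4R,8E)-4,8-dimethyl-10-phenyldec-8-en-2-one
Product: 10 (S)-2-[(2R,6E)-2,6-dimethyl-8-phenyloct-6-en-1-yl]-2-methyloxetane, via epoxide 9 (not isolated)
Conditions: Me3S(O)I (2.4 equiv), NaH (2.4 equiv), LaLi3(binaphthoxide)3 (5 mol %), tris(2,4,6-trimethoxyphenyl)phosphine oxide (5 mol %), 5 Å MS, THF, 23 °C then 45 °C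
Reagents that add atoms: trimethylsulfoxonium iodide C[S+](C)(C)=O.[I-]
Why: Catalytic asymmetric Corey–Chaykovsky epoxidation of the methyl ketone, in which the lanthanum–lithium binaphthoxide catalyst tells methyl from the CH2 branch and sets the quaternary C–O centre as S, is followed in the same flask by ylide ring expansion of the epoxide at its CH2 carbon, which leaves that centre untouched.

Step 5
Reactants: 10 (S)-2-[(2R,6E)-2,6-dimethyl-8-phenyloct-6-en-1-yl]-2-methyloxetane
Product: 11 (3R,5R,9E)-3-hydroperoxy-3,5,9-trimethyl-11-phenylundec-9-en-1-ol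
Conditions: H2O2 (anhydrous, in Et2O, 5 equiv), Me3SiOTf (0.3 equiv), Et2O, −78 to 0 °C
Reagents that add atoms: hydrogen peroxide OO
Why: Lewis-acid-activated perhydrolysis of the strained oxetane takes place at the tertiary carbon with inversion, turning the S ether centre into the R tertiary hydroperoxide, while the chain alkene is inert because no peracid is present.

Step 6
Reactants: 11 (3R,5R,9E)-3-hydroperoxy-3,5,9-trimethyl-11-phenylundec-9-en-1-ol
Product: 12 (3R,5R,9E)-3,5,9-trimethyl-11-phenyl-3-(triethylsilylperoxy)undec-9-en-1-ol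
Conditions: Et3SiCl (1.05 equiv), Et3N, CH2Cl2, −40 °C
Reagents that add atoms: chlorotriethylsilane CC[Si](Cl)(CC)CC
Why: Chemoselective O-silylation is expected because the hydroperoxide is more acidic and a stronger alpha-effect nucleophile than the primary alcohol, which reacts only slowly with Et3SiCl and Et3N without a nucleophilic catalyst; no stereocentre is affected.

Step 7
Reactants: 12 (3R,5R,9E)-3,5,9-trimethyl-11-phenyl-3-(triethylsilylperoxy)undec-9-en-1-ol
Product: 13 (3R,5R,9E)-3,5,9-trimethyl-11-phenyl-3-(triethylsilylperoxy)undec-9-enoic acid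
Conditions: TEMPO (0.2 equiv), PhI(OAc)2 (2.2 equiv), MeCN/H2O, 0 to 23 °C
Reagents that add atoms: water O
Why: Oxoammonium (TEMPO) oxidation of the primary alcohol through the aldehyde hydrate to the acid is mild enough for the silyl peroxide and does not touch the alkene.

Step 8
Reactants: 13 (3R,5R,9E)-3,5,9-trimethyl-11-phenyl-3-(triethylsilylperoxy)undec-9-enoic acid
Product: 15 (5R,7R,11E)-2-diazo-5,7,11-trimethyl-13-phenyl-5-(triethylsilylperoxy)tridec-11-en-3-one, via acyl chloride 14 (not isolated)
Conditions: 1-chloro-N,N,2-trimethylprop-1-en-1-amine, CH2Cl2, 0 °C; then CH3CHN2 (2.5 equiv), Et2O, −10 °C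
Reagents that add atoms: diazoethane CC=[N+]=[N-]
Why: Arndt–Eistert-type acylation of diazoethane by the acyl chloride, which is made under neutral conditions with the α-chloroenamine so that the silyl peroxide survives, gives the α-methyl diazo ketone, the excess diazoethane taking up HCl.

Step 9
Reactants: 15 (5R,7R,11E)-2-diazo-5,7,11-trimethyl-13-phenyl-5-(triethylsilylperoxy)tridec-11-en-3-one; 16 ethoxyacetylene
Product: 18 3-ethoxy-4-methyl-4-[(2R,4R,8E)-2,4,8-trimethyl-10-phenyl-2-(triethylsilylperoxy)dec-8-en-1-yl]cyclobut-2-en-1-one (both C4 epimers), via ketene 17 (not isolated)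
Conditions: hν (365 nm), 16 (5 equiv), CH2Cl2, 20 °C
Reagents that add atoms: none
Why: Irradiation at 365 nm excites only the diazo ketone, which loses N2 with 1,2-shift of the C4 methylene from the carbonyl carbon to the diazo carbon (Wolff rearrangement) and gives methyl alkyl ketene 17. The unsubstituted, nucleophilic carbon of ethoxyacetylene attacks the ketene carbonyl carbon and the dipolar intermediate collapses by bonding the ketene α-carbon to the ethoxy-bearing carbon, which is the bond between the later lactone-oxygen-bearing carbon and the later hemiketal carbon. The closest known reaction type is the photochemical Wolff rearrangement coupled to the ketene–alkoxyalkyne [2+2] cycloaddition that gives 3-alkoxycyclobutenones. The four-membered ring is closed in a formal thermal [2+2] mode, two bonds being formed and the second one by collapse of the zwitterion. The new quaternary carbon is formed without facial control, which is tolerated because it loses its stereogenicity in dione 19 of step 10, and no existing centre is touched. The step needs regioselectivity and chemoselectivity: the polarisation of the ynol ether secures the first, and the 365 nm window (the silyl peroxide does not absorb), the preference of the excited diazo ketone for concerted migration over 1,2-hydride shift and the excess of alkyne secure the second.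

Step 10
Reactants: 18 3-ethoxy-4-methyl-4-[(2R,4R,8E)-2,4,8-trimethyl-10-phenyl-2-(triethylsilylperoxy)dec-8-en-1-yl]cyclobut-2-en-1-one (both C4 epimers)
Product: 21 (1R,4R,6R)-4-[(2R,6E)-2,6-dimethyl-8-phenyloct-6-en-1-yl]-1-hydroxy-4,6-dimethyl-2,3,7-trioxabicyclo[4.3.0]nonan-8-one, via hydroperoxy dione 19 (not isolated), via bicyclic peroxyhemiketal 20 (not isolated)
Conditions: 1 M aq. H2SO4, THF, 23 °C; then CF3CH2OH, 30% aq. H2O2 (3 equiv), 0 °C
Reagents that add atoms: water O; hydrogen peroxide OO
Why: Acid hydrolysis of the vinylogous ester and of the silyl peroxide gives dione 19, in which the methyl-bearing ring carbon is no longer stereogenic so that both epimers of 18 converge; the tertiary hydroperoxide then closes reversibly on one of the two diastereotopic carbonyls as the six-membered, necessarily cis-fused peroxyhemiketal 20, which should favour the chair with the branched chain equatorial and the C4 methyl axial, and Baeyer–Villiger oxidation of the remaining strained ketone by H2O2 inserts oxygen next to the quaternary carbon with retention, fixing C6 as R and C1 as R.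

Compound list
1 | 5-hexyn-1-ol | C#CCCCCO | starting material
2 | benzyl bromide | BrCc1ccccc1 | starting material
3 | dimethylaluminium (E)-alkenylalane alkoxide (formed in situ) | C/C(=C\[Al](C)C)CCCCO[Al](C)C | intermediate
4 | (E)-5-methyl-7-phenylhept-5-en-1-ol | C/C(=C\Cc1ccccc1)CCCCO | intermediate
5 | 1-(triphenylphosphoranylidene)propan-2-one | CC(=O)C=P(c1ccccc1)(c1ccccc1)c1ccccc1 | starting material
6 | (E)-5-methyl-7-phenylhept-5-enal (formed in situ) | C/C(=C\Cc1ccccc1)CCCC=O | intermediate
7 | (3E,8E)-8-methyl-10-phenyldeca-3,8-dien-2-one | C/C(=C\Cc1ccccc1)CCC/C=C/C(C)=O | intermediate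
8 | (4R,8E)-4,8-dimethyl-10-phenyldec-8-en-2-one | C/C(=C\Cc1ccccc1)CCC[C@@H](C)CC(C)=O | intermediate
9 | (S)-2-[(2R,6E)-2,6-dimethyl-8-phenyloct-6-en-1-yl]-2-methyloxirane (formed in situ) | C/C(=C\Cc1ccccc1)CCC[C@@H](C)C[C@@]1(C)CO1 | intermediate
10 | (S)-2-[(2R,6E)-2,6-dimethyl-8-phenyloct-6-en-1-yl]-2-methyloxetane | C/C(=C\Cc1ccccc1)CCC[C@@H](C)C[C@@]1(C)CCO1 | intermediate
11 | (3R,5R,9E)-3-hydroperoxy-3,5,9-trimethyl-11-phenylundec-9-en-1-ol | C/C(=C\Cc1ccccc1)CCC[C@@H](C)C[C@](OO)(C)CCO | intermediate
12 | (3R,5R,9E)-3,5,9-trimethyl-11-phenyl-3-(triethylsilylperoxy)undec-9-en-1-ol | C/C(=C\Cc1ccccc1)CCC[C@@H](C)C[C@](OO[Si](CC)(CC)CC)(C)CCO | intermediate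
13 | (3R,5R,9E)-3,5,9-trimethyl-11-phenyl-3-(triethylsilylperoxy)undec-9-enoic acid | C/C(=C\Cc1ccccc1)CCC[C@@H](C)C[C@](OO[Si](CC)(CC)CC)(C)CC(=O)O | intermediate
14 | (3R,5R,9E)-3,5,9-trimethyl-11-phenyl-3-(triethylsilylperoxy)undec-9-enoyl chloride (formed in situ) | C/C(=C\Cc1ccccc1)CCC[C@@H](C)C[C@](OO[Si](CC)(CC)CC)(C)CC(=O)Cl | intermediate
15 | (5R,7R,11E)-2-diazo-5,7,11-trimethyl-13-phenyl-5-(triethylsilylperoxy)tridec-11-en-3-one | C/C(=C\Cc1ccccc1)CCC[C@@H](C)C[C@](OO[Si](CC)(CC)CC)(C)CC(=O)C(C)=[N+]=[N-] | intermediate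
16 | ethoxyacetylene | CCOC#C | starting material
17 | (4R,6R,10E)-2,4,6,10-tetramethyl-12-phenyl-4-(triethylsilylperoxy)dodeca-1,10-dien-1-one (ketene, formed in situ) | C/C(=C\Cc1ccccc1)CCC[C@@H](C)C[C@](OO[Si](CC)(CC)CC)(C)CC(C)=C=O | intermediate
18 | 3-ethoxy-4-methyl-4-[(2R,4R,8E)-2,4,8-trimethyl-10-phenyl-2-(triethylsilylperoxy)dec-8-en-1-yl]cyclobut-2-en-1-one (both C4 epimers) | C/C(=C\Cc1ccccc1)CCC[C@@H](C)C[C@](OO[Si](CC)(CC)CC)(C)CC1(C)C(=O)C=C1OCC | intermediate
19 | 2-[(2R,4R,8E)-2-hydroperoxy-2,4,8-trimethyl-10-phenyldec-8-en-1-yl]-2-methylcyclobutane-1,3-dione (formed in situ) | C/C(=C\Cc1ccccc1)CCC[C@@H](C)C[C@](OO)(C)CC1(C)C(=O)CC1=O | intermediate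
20 | (1R,4R,6S)-4-[(2R,6E)-2,6-dimethyl-8-phenyloct-6-en-1-yl]-1-hydroxy-4,6-dimethyl-2,3-dioxabicyclo[4.2.0]octan-7-one (formed in situ) | C/C(=C\Cc1ccccc1)CCC[C@@H](C)C[C@]1(C)C[C@@]2(C)C(=O)C[C@@]2(O)OO1 | intermediate
21 | (1R,4R,6R)-4-[(2R,6E)-2,6-dimethyl-8-phenyloct-6-en-1-yl]-1-hydroxy-4,6-dimethyl-2,3,7-trioxabicyclo[4.3.0]nonan-8-one (CNP0361739.2) | C/C(=C\Cc1ccccc1)CCC[C@@H](C)C[C@]1(C)C[C@@]2(C)OC(=O)C[C@@]2(O)OO1 | target

Total step count: 10. Longest linear sequence: 10 steps (from 5-hexyn-1-ol).

Steps most likely to fail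

1. Step 10. The two diastereotopic carbonyls of the dione may be discriminated only weakly during hemiketal formation and ring expansion, which would give low selectivity at C6. The strained dione may also be opened hydrolytically, and the chain alkene may be epoxidised. Fallback (sets out from 18, comes back at 21): the ring expansion is moved in front of the hydrolysis. Baeyer–Villiger oxidation of cyclobutenone 18 with Me3SiOOSiMe3 and catalytic Me3SiOTf (CH2Cl2, −40 °C), in which the quaternary sp3 carbon migrates in preference to the vinyl carbon, would give the ethyl tetronate as two C5 epimers. These are diastereomers and would be separated on silica. The wanted isomer, (5R)-4-ethoxy-5-methyl-5-[(2R,4R,8E)-2,4,8-trimethyl-10-phenyl-2-(triethylsilylperoxy)dec-8-en-1-yl]furan-2(5H)-one F1, is then treated with TsOH in wet THF. This removes the silyl group, lets the hydroperoxide add to C4 of the tetronate and exchanges ethoxy for hydroxy to give 21. C6 is then fixed by separation instead of by equilibration.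

2. Step 9. The carbene may undergo 1,2-hydride shift to a vinyl ketone instead of the Wolff shift, the ketene may dimerise before it is trapped, and the O–O bond may be photolysed. Fallback (sets out from 15, comes back at 18): rearrangement and cycloaddition are separated. Wolff rearrangement in aqueous dioxane (AgO2CPh cat., Et3N, 23 °C) traps the ketene with water as (4R,6R,10E)-2,4,6,10-tetramethyl-12-phenyl-4-(triethylsilylperoxy)dodec-10-enoic acid F2 (both C2 epimers). Oxalyl chloride with catalytic DMF gives (4R,6R,10E)-2,4,6,10-tetramethyl-12-phenyl-4-(triethylsilylperoxy)dodec-10-enoyl chloride F3. Slow addition of Et3N to F3 and excess ethoxyacetylene (toluene, 23 °C) regenerates the ketene by dehydrochlorination without light and gives 18.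

3. Step 4. The β-branched methyl ketone may enolise under the ylide conditions, catalyst control may be insufficient (erosion of configuration at the future peroxide carbon), and the ring expansion may stop at the epoxide. Fallback (sets out from 8, comes back at 10):
   - Horner–Wadsworth–Emmons olefination ((EtO)2P(O)CH2CO2Et, NaH, THF) and separation of the E isomer give ethyl (2E,5R,9E)-3,5,9-trimethyl-11-phenylundeca-2,9-dienoate F4.
   - i-Bu2AlH gives (2E,5R,9E)-3,5,9-trimethyl-11-phenylundeca-2,9-dien-1-ol F5.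
   - Sharpless asymmetric epoxidation (Ti(OiPr)4, L-(+)-diethyl tartrate, t-BuOOH, −20 °C), directed by the hydroxyl so that the isolated alkene is spared, gives [(2S,3S)-3-[(2R,6E)-2,6-dimethyl-8-phenyloct-6-en-1-yl]-3-methyloxiran-2-yl]methanol F6.
   - NaAlH2(OCH2CH2OMe)2 opens the epoxide at C2 to (3S,5R,9E)-3,5,9-trimethyl-11-phenylundec-9-ene-1,3-diol F7.
   - TsCl in pyridine gives (3S,5R,9E)-3-hydroxy-3,5,9-trimethyl-11-phenylundec-9-en-1-yl 4-methylbenzenesulfonate F8, and KOtBu closes it to oxetane 10 with the tertiary centre untouched.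

Further compounds
F1 | step 10 | (5R)-4-ethoxy-5-methyl-5-[(2R,4R,8E)-2,4,8-trimethyl-10-phenyl-2-(triethylsilylperoxy)dec-8-en-1-yl]furan-2(5H)-one | C/C(=C\Cc1ccccc1)CCC[C@@H](C)C[C@](OO[Si](CC)(CC)CC)(C)C[C@@]1(C)OC(=O)C=C1OCC
F2 | step 9 | (4R,6R,10E)-2,4,6,10-tetramethyl-12-phenyl-4-(triethylsilylperoxy)dodec-10-enoic acid (both C2 epimers) | C/C(=C\Cc1ccccc1)CCC[C@@H](C)C[C@](OO[Si](CC)(CC)CC)(C)CC(C)C(=O)O
F3 | step 9 | (4R,6R,10E)-2,4,6,10-tetramethyl-12-phenyl-4-(triethylsilylperoxy)dodec-10-enoyl chloride (both C2 epimers) | C/C(=C\Cc1ccccc1)CCC[C@@H](C)C[C@](OO[Si](CC)(CC)CC)(C)CC(C)C(=O)Cl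
F4 | step 4 | ethyl (2E,5R,9E)-3,5,9-trimethyl-11-phenylundeca-2,9-dienoate | C/C(=C\Cc1ccccc1)CCC[C@@H](C)C/C(C)=C/C(=O)OCC
F5 | step 4 | (2E,5R,9E)-3,5,9-trimethyl-11-phenylundeca-2,9-dien-1-ol | C/C(=C\Cc1ccccc1)CCC[C@@H](C)C/C(C)=C/CO
F6 | step 4 | [(2S,3S)-3-[(2R,6E)-2,6-dimethyl-8-phenyloct-6-en-1-yl]-3-methyloxiran-2-yl]methanol | C/C(=C\Cc1ccccc1)CCC[C@@H](C)C[C@@]1(C)[C@H](CO)O1
F7 | step 4 | (3S,5R,9E)-3,5,9-trimethyl-11-phenylundec-9-ene-1,3-diol | C/C(=C\Cc1ccccc1)CCC[C@@H](C)C[C@@](O)(C)CCO
F8 | step 4 | (3S,5R,9E)-3-hydroxy-3,5,9-trimethyl-11-phenylundec-9-en-1-yl 4-methylbenzenesulfonate | C/C(=C\Cc1ccccc1)CCC[C@@H](C)C[C@@](O)(C)CCOS(=O)(=O)c1ccc(C)cc1
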